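**Retrosynthetic overview**
1. Target ⇒ (E,Z,Z,E)-tetraene 29 by a thermal 8π/6π electrocyclisation cascade ⇒ Suzuki union of east (Z)-trienyl iodide 19 and west (Z)-dienylboronate 28.
2. East: the oxabicyclo[2.2.1] core ⇒ C3–C2′ bond of pyranone 10, made with reversed polarity. The β-ketolactone enol becomes an enolonium (λ3-iodanyl enolate) and is attacked by its own diene arm, closing cyclopentanone and γ-lactone and setting both quaternary carbons at once.
3. 10 ⇒ anti-aldol of β-ketoimide 7 with dienal 3, then lactonisation.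
4. West: tiglaldehyde + ethynyl Grignard, lipase resolution, carboalumination/Negishi coupling with (Z)-bromopropenylboronate 26 (from propyne).
5. Ring order: δ-lactone → [2.2.1] ketolactone → cyclooctatriene → cyclobutane/cyclohexadiene (bicyclo[4.2.0]octadiene).

Assumption: the SMILES is taken as the full definition of shimalactone B (carbinol R; oxabicycle 1S,4S,6R,7S); the labels C3, C5, C6 and C2′ used below refer to pyranone 10.

**Route**

Step 1
Reactants: 1 methacrolein (2-methylprop-2-enal); 2 2-(triphenylphosphoranylidene)propanal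
Product: 3 (2E)-2,4-dimethylpenta-2,4-dienal
Conditions: CH2Cl2, 40 °C, 16 h
Reagents that add atoms: none
Why: Wittig olefination with a stabilised formyl ylide gives the (E)-trisubstituted enal, and the more conjugated product reacts on only slowly.

Step 2
Reactants: 4 (4R)-4-benzyl-3-propanoyl-1,3-oxazolidin-2-one; 5 propanoyl chloride
Product: 7 (4R)-4-benzyl-3-[(2S)-2-methyl-3-oxopentanoyl]-1,3-oxazolidin-2-one, via lithium Z-enolate 6 (not isolated)
Conditions: LiN(i-Pr)2 (1.1 equiv), THF, −78 °C; then 5, −78 °C, 10 min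
Reagents that add atoms: none
Why: Evans acylation of the chelated Z-enolate: the acid chloride approaches the face opposite the benzyl group (same sense as alkylation), setting C2 as S, and allylic (A1,3) strain keeps the product from epimerising.

Step 3
Reactants: 7 (4R)-4-benzyl-3-[(2S)-2-methyl-3-oxopentanoyl]-1,3-oxazolidin-2-one; 3 (2E)-2,4-dimethylpenta-2,4-dienal
Product: 9 (4R)-4-benzyl-3-[(2S,4R,5S,6E)-5-hydroxy-2,4,6,8-tetramethyl-3-oxonona-6,8-dienoyl]-1,3-oxazolidin-2-one, via boron E-enolate 8 (not isolated)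
Conditions: (c-C6H11)2BCl (1.3 equiv), EtNMe2 (1.5 equiv), Et2O, 0 °C; then 3, −78 → −20 °C; MeOH, pH 7 buffer, 30% H2O2, 0 °C
Reagents that add atoms: none
Why: Boron-mediated anti-aldol of a β-ketoimide: the E-enolate forms on the ethyl side only, the chair (Zimmerman–Traxler) transition state gives 4,5-anti, and the adjacent C2 methyl centre (not the remote auxiliary) directs the aldehyde to give 2,4-anti, i.e. 4R,5S.

Step 4
Reactants: 9 (4R)-4-benzyl-3-[(2S,4R,5S,6E)-5-hydroxy-2,4,6,8-tetramethyl-3-oxonona-6,8-dienoyl]-1,3-oxazolidin-2-one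
Product: 10 (5R,6S)-4-hydroxy-3,5-dimethyl-6-[(2E)-4-methylpenta-2,4-dien-2-yl]-5,6-dihydro-2H-pyran-2-one (enol form of the pyran-2,4-dione)
Conditions: DBU (1,8-diazabicyclo[5.4.0]undec-7-ene, 1.2 equiv), CH2Cl2, 0 → 23 °C; 1 M HCl wash
Reagents that add atoms: none
Why: Lactonisation by intramolecular acyl transfer: the C5 hydroxyl attacks the activated imide carbonyl through a six-membered transition state and expels the oxazolidinone; C5 and C6 are untouched and C3 becomes the enol carbon.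

Step 5
Reactants: 10 (5R,6S)-4-hydroxy-3,5-dimethyl-6-[(2E)-4-methylpenta-2,4-dien-2-yl]-5,6-dihydro-2H-pyran-2-one
Product: 13 (2E)-2-methyl-3-[(1S,4S,6R,7S)-4,6,7-trimethyl-3,5-dioxo-2-oxabicyclo[2.2.1]heptan-7-yl]prop-2-enal, via iodanyl enolate 11 (not isolated), via allylic alcohol 12 (not isolated)
Conditions: PhI(OAc)2 (1.1 equiv), NaHCO3 (5 equiv), (CF3)2CHOH/H2O (10:1), −20 → 0 °C; then TEMPO (2,2,6,6-tetramethylpiperidin-1-oxyl, 10 mol %), PhI(OAc)2 (1.2 equiv), CH2Cl2, 23 °C
Reagents that add atoms: water, O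
Why: Proposed new method: the 3-methyl enol exchanges a ligand on PhI(OAc)2 to give O-iodanyl enolate 11, an enolonium equivalent that cannot collapse to an iodonium ylide because C3 bears no hydrogen; with the C6 arm axial, the diene terminus C2′ (a π-nucleophile) attacks the now electrophilic C3 in a 5-exo closure with loss of PhI, and water captures the resulting 2-methylallyl cation at its primary end to give E-allylic alcohol 12, which the same oxidant with TEMPO (oxoammonium oxidation) takes to the enal; C4 of the bicycle can only form on the face carrying the C6 arm, and C7 is set by the rotamer that puts the flat alkenyl arm over the C5–H side and the methyl group over the ring oxygen; the closest known reactions are trivalent-iodine α-oxygenation and α-arylation of 2-substituted 1,3-dicarbonyls, enolonium allylation with allylsilanes, and the acid-mediated cationic closure of this ring system in the opposite polarity sense.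

Step 6
Reactants: 13 (2E)-2-methyl-3-[(1S,4S,6R,7S)-4,6,7-trimethyl-3,5-dioxo-2-oxabicyclo[2.2.1]heptan-7-yl]prop-2-enal; 2 2-(triphenylphosphoranylidene)propanal
Product: 14 (2E,4E)-2,4-dimethyl-5-[(1S,4S,6R,7S)-4,6,7-trimethyl-3,5-dioxo-2-oxabicyclo[2.2.1]heptan-7-yl]penta-2,4-dienal
Conditions: 2 (1.5 equiv), toluene, 90 °C, 24 h
Reagents that add atoms: none
Why: E-selective Wittig olefination with the stabilised formyl ylide, which does not touch the hindered ketone or the lactone.

Step 7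
Reactants: 14 (2E,4E)-2,4-dimethyl-5-[(1S,4S,6R,7S)-4,6,7-trimethyl-3,5-dioxo-2-oxabicyclo[2.2.1]heptan-7-yl]penta-2,4-dienal; 15 ethyltriphenylphosphonium iodide
Product: 19 (1S,4S,6R,7S)-7-[(1E,3E,5Z)-6-iodo-2,4-dimethylhepta-1,3,5-trien-1-yl]-4,6,7-trimethyl-2-oxabicyclo[2.2.1]heptane-3,5-dione, via ethylidene ylide 16 (not isolated), via iodoethylphosphonium iodide 17 (not isolated), via iodo ylide 18 (not isolated)
Conditions: 15, n-BuLi, THF, 23 °C; I2, −78 °C; NaN(SiMe3)2, −20 °C; then 14, −78 → −20 °C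
Reagents that add atoms: iodine, II
Why: Stork–Zhao-type iodo-olefination: the non-stabilised α-iodo ylide adds to the aldehyde under kinetic control to give the (Z)-2-iodoalkene (iodine cis to the chain), and at −78 °C with no excess base the hindered ketone and C6–H are left alone.

Step 8
Reactants: 20 tiglaldehyde ((2E)-2-methylbut-2-enal); 21 ethynylmagnesium bromide
Product: 22 rac-(4E)-4-methylhex-4-en-1-yn-3-ol
Conditions: THF, 0 °C; sat. aq. NH4Cl
Reagents that add atoms: none
Why: 1,2-Addition of an alkynyl Grignard reagent to an α-branched enal; the carbinol centre is formed racemic.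

Step 9
Reactants: 22 rac-(4E)-4-methylhex-4-en-1-yn-3-ol
Product: 23 (3S,4E)-4-methylhex-4-en-1-yn-3-ol
Conditions: Novozym 435 (immobilised Candida antarctica lipase B), vinyl acetate (0.6 equiv), hexane, 30 °C, stopped at about 52% conversion
Reagents that add atoms: none
Why: Lipase kinetic resolution (Kazlauskas rule, ethynyl as the small group): the (R)-alcohol is acetylated and the (S)-alcohol remains, which has the spatial arrangement of the target carbinol (it becomes R by CIP once the alkyne is elaborated).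

Step 10
Reactants: 24 propyne
Product: 26 2-[(1Z)-2-bromoprop-1-en-1-yl]-4,4,5,5-tetramethyl-1,3,2-dioxaborolane, via dibromoborane 25 (not isolated)
Conditions: BBr3 (1.0 equiv), CH2Cl2, −78 → 23 °C; then pinacol, −78 → 23 °C
Reagents that add atoms: boron tribromide, BrB(Br)Br; pinacol, CC(C)(O)C(C)(C)O
Why: syn-Bromoboration of a terminal alkyne (bromine to the internal carbon, boron to the terminal carbon, same side) then esterification gives the (Z)-β-bromoalkenylboronate.

Step 11
Reactants: 23 (3S,4E)-4-methylhex-4-en-1-yn-3-ol; 26 2-[(1Z)-2-bromoprop-1-en-1-yl]-4,4,5,5-tetramethyl-1,3,2-dioxaborolane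
Product: 28 (2E,4R,5E,7Z)-3,5,7-trimethyl-8-(4,4,5,5-tetramethyl-1,3,2-dioxaborolan-2-yl)octa-2,5,7-trien-4-ol, via alkenylalane 27 (not isolated)
Conditions: Me3Al (3 equiv), Cp2ZrCl2 (0.2 equiv), H2O (1 equiv), CH2Cl2, −20 → 0 °C; volatiles removed in vacuo; then 26, Pd(P(t-Bu)3)2 (3 mol %), ZnBr2 (0.5 equiv), THF, 23 °C; aq. NaHCO3/KNaC4H4O6 work-up
Reagents that add atoms: trimethylaluminium, C[Al](C)C
Why: Zirconium-catalysed carboalumination (syn, methyl to the internal carbon; water-accelerated so it runs cold on the aluminium alkoxide) gives the (E)-alkenylalane, which undergoes Negishi cross-coupling at the C–Br bond with retention on both partners, leaving the C–B bond and the carbinol centre intact and fixing the 5E and 7Z double bonds.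

Step 12
Reactants: 19 (1S,4S,6R,7S)-7-[(1E,3E,5Z)-6-iodo-2,4-dimethylhepta-1,3,5-trien-1-yl]-4,6,7-trimethyl-2-oxabicyclo[2.2.1]heptane-3,5-dione; 28 (2E,4R,5E,7Z)-3,5,7-trimethyl-8-(4,4,5,5-tetramethyl-1,3,2-dioxaborolan-2-yl)octa-2,5,7-trien-4-ol
Product: 31 shimalactone B, via tetraene 29 (not isolated), via cyclooctatriene 30 (not isolated)
Conditions: Pd(P(t-Bu)3)2 (5 mol %), CsF (3 equiv), THF/H2O (20:1), degassed, dark, 23 → 50 °C; preparative HPLC
Reagents that add atoms: none
Why: Suzuki–Miyaura coupling with retention gives the (E,Z,Z,E)-tetraene, which undergoes thermal conrotatory 8π then disrotatory 6π electrocyclisation (Woodward–Hoffmann rules); the E termini place the carbinol arm and the C8 arm trans on the cyclooctatriene, and the 6π closure gives the cis-fused ring with the angular methyl away from the side chain, so the four new centres are fixed relative to each other; the helical sense relative to the carbinol is only partly controlled, so the other helical diastereomer (shimalactone A) forms alongside and 31 is separated by HPLC.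

**Compound list**
1 | methacrolein | CC(=C)C=O | starting material
2 | 2-(triphenylphosphoranylidene)propanal | CC(C=O)=P(c1ccccc1)(c1ccccc1)c1ccccc1 | starting material
3 | (2E)-2,4-dimethylpenta-2,4-dienal | O=C/C(C)=C/C(C)=C | intermediate
4 | (4R)-4-benzyl-3-propanoyl-1,3-oxazolidin-2-one | CCC(=O)N1[C@H](Cc2ccccc2)COC1=O | starting material
5 | propanoyl chloride | CCC(=O)Cl | starting material
6 | lithium Z-enolate of 4 | C/C=C(\O[Li])N1[C@H](Cc2ccccc2)COC1=O | intermediate (not isolated)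
7 | (4R)-4-benzyl-3-[(2S)-2-methyl-3-oxopentanoyl]-1,3-oxazolidin-2-one | CCC(=O)[C@H](C)C(=O)N1[C@H](Cc2ccccc2)COC1=O | intermediate
8 | dicyclohexylboron E-enolate of 7 | C/C=C(/OB(C1CCCCC1)C1CCCCC1)[C@H](C)C(=O)N1[C@H](Cc2ccccc2)COC1=O | intermediate (not isolated)
9 | (4R)-4-benzyl-3-[(2S,4R,5S,6E)-5-hydroxy-2,4,6,8-tetramethyl-3-oxonona-6,8-dienoyl]-1,3-oxazolidin-2-one | C=C(C)/C=C(\C)[C@@H](O)[C@@H](C)C(=O)[C@H](C)C(=O)N1[C@H](Cc2ccccc2)COC1=O | intermediate
10 | (5R,6S)-4-hydroxy-3,5-dimethyl-6-[(2E)-4-methylpenta-2,4-dien-2-yl]-5,6-dihydro-2H-pyran-2-one (enol form of the pyran-2,4-dione) | C=C(C)/C=C(\C)[C@H]1OC(=O)C(C)=C(O)[C@@H]1C | intermediate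
11 | acetoxy(phenyl)-λ3-iodanyl enol ether of 10 (iodine on the C4 oxygen) | C=C(C)/C=C(\C)[C@H]1OC(=O)C(C)=C(OI(OC(C)=O)c2ccccc2)[C@@H]1C | intermediate (not isolated)
12 | (1S,4S,6R,7S)-7-[(1E)-3-hydroxy-2-methylprop-1-en-1-yl]-4,6,7-trimethyl-2-oxabicyclo[2.2.1]heptane-3,5-dione | OC/C(C)=C/[C@]1(C)[C@H]2OC(=O)[C@]1(C)C(=O)[C@@H]2C | intermediate (not isolated)
13 | (2E)-2-methyl-3-[(1S,4S,6R,7S)-4,6,7-trimethyl-3,5-dioxo-2-oxabicyclo[2.2.1]heptan-7-yl]prop-2-enal | O=C/C(C)=C/[C@]1(C)[C@H]2OC(=O)[C@]1(C)C(=O)[C@@H]2C | intermediate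
14 | (2E,4E)-2,4-dimethyl-5-[(1S,4S,6R,7S)-4,6,7-trimethyl-3,5-dioxo-2-oxabicyclo[2.2.1]heptan-7-yl]penta-2,4-dienal | O=C/C(C)=C/C(C)=C/[C@]1(C)[C@H]2OC(=O)[C@]1(C)C(=O)[C@@H]2C | intermediate
15 | ethyltriphenylphosphonium iodide | CC[P+](c1ccccc1)(c1ccccc1)c1ccccc1.[I-] | starting material
16 | ethylidenetriphenylphosphorane | CC=P(c1ccccc1)(c1ccccc1)c1ccccc1 | intermediate (not isolated)
17 | (1-iodoethyl)triphenylphosphonium iodide | CC(I)[P+](c1ccccc1)(c1ccccc1)c1ccccc1.[I-] | intermediate (not isolated)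
18 | (1-iodoethylidene)triphenylphosphorane | CC(I)=P(c1ccccc1)(c1ccccc1)c1ccccc1 | intermediate (not isolated)
19 | (1S,4S,6R,7S)-7-[(1E,3E,5Z)-6-iodo-2,4-dimethylhepta-1,3,5-trien-1-yl]-4,6,7-trimethyl-2-oxabicyclo[2.2.1]heptane-3,5-dione | C/C(I)=C/C(C)=C/C(C)=C/[C@]1(C)[C@H]2OC(=O)[C@]1(C)C(=O)[C@@H]2C | intermediate
20 | tiglaldehyde, (2E)-2-methylbut-2-enal | C/C=C(\C)C=O | starting material
21 | ethynylmagnesium bromide | C#C[Mg]Br | starting material
22 | rac-(4E)-4-methylhex-4-en-1-yn-3-ol | C/C=C(\C)C(O)C#C | intermediate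
23 | (3S,4E)-4-methylhex-4-en-1-yn-3-ol | C/C=C(\C)[C@@H](O)C#C | intermediate
24 | propyne | CC#C | starting material
25 | dibromo[(1Z)-2-bromoprop-1-en-1-yl]borane | C/C(Br)=C/B(Br)Br | intermediate (not isolated)
26 | 2-[(1Z)-2-bromoprop-1-en-1-yl]-4,4,5,5-tetramethyl-1,3,2-dioxaborolane | C/C(Br)=C/B1OC(C)(C)C(C)(C)O1 | intermediate
27 | (E)-alkenyl(dimethyl)alane from 23, as its dimethylaluminium alkoxide | C/C=C(\C)[C@@H](O[Al](C)C)/C(C)=C/[Al](C)C | intermediate (not isolated)
28 | (2E,4R,5E,7Z)-3,5,7-trimethyl-8-(4,4,5,5-tetramethyl-1,3,2-dioxaborolan-2-yl)octa-2,5,7-trien-4-ol | C/C=C(\C)[C@@H](O)/C(C)=C/C(C)=C\B1OC(C)(C)C(C)(C)O1 | intermediate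
29 | (1S,4S,6R,7S)-7-[(1E,3E,5Z,7Z,9E,11R,12E)-11-hydroxy-2,4,6,8,10,12-hexamethyltetradeca-1,3,5,7,9,12-hexaen-1-yl]-4,6,7-trimethyl-2-oxabicyclo[2.2.1]heptane-3,5-dione | C/C=C(\C)[C@@H](O)/C(C)=C/C(C)=C\C(C)=C/C(C)=C/C(C)=C/[C@]1(C)[C@H]2OC(=O)[C@]1(C)C(=O)[C@@H]2C | intermediate (not isolated)
30 | 7,8-trans-cycloocta-1,3,5-triene from conrotatory closure of 29: C7 bears CH3 and the (R)-carbinol arm, C8 bears H and the propenyl-oxabicycle arm, the two arms trans, absolute sense as in 31 | C/C=C(\C)[C@@H](O)[C@@]1(C)/C=C(C)\C=C(C)/C=C(C)\[C@@H]1/C(C)=C/[C@]1(C)[C@H]2OC(=O)[C@]1(C)C(=O)[C@@H]2C | intermediate (not isolated)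
31 | shimalactone B | C/C=C(\C)[C@@H](O)[C@@]1(C)[C@@H]2C(C)=CC(C)=C[C@]2(C)[C@@H]1/C(C)=C/[C@]1(C)[C@H]2OC(=O)[C@]1(C)C(=O)[C@@H]2C | target

**Step count and risks**
Total steps: 12. Longest linear sequence: 7 steps (2, 3, 4, 5, 6, 7, 12; the branch from methacrolein through step 1 is equally long).

Steps most likely to fail:

Step 5 (enolonium ring closure). This is an unprecedented closure. Water or acetate may add to C3 instead of the diene, the oxidant may attack the diene, and the C7 facial preference and the E/Z ratio of the new alkene may be modest. The fallback sets out from 10 and returns at 13. Treat 10 with catalytic TfOH in CH2Cl2/(CF3)2CHOH: protonation of the diene CH2 terminus gives an allyl cation centred on C2′, and the enol closes onto it in the normal polarity sense to give (1S,4S,6R,7S)-4,6,7-trimethyl-7-(2-methylprop-1-en-1-yl)-2-oxabicyclo[2.2.1]heptane-3,5-dione F1. SeO2 in dioxane at 80 °C then oxidises the E-methyl group of the isobutenyl arm to give enal 13.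

Step 7 (iodo-olefination). The basic ylide may enolise C6 or open the strained ketolactone, and yields of this reaction are often moderate. The fallback sets out from 14 and returns at 29. CBr4/PPh3 (CH2Cl2, 0 °C) converts 14 into (1S,4S,6R,7S)-7-[(1E,3E)-6,6-dibromo-2,4-dimethylhexa-1,3,5-trien-1-yl]-4,6,7-trimethyl-2-oxabicyclo[2.2.1]heptane-3,5-dione F2. Trans-selective mono-methylation with Me2Zn and Pd(P(t-Bu)3)2 in THF replaces the bromine trans to the chain and gives (1S,4S,6R,7S)-7-[(1E,3E,5Z)-6-bromo-2,4-dimethylhepta-1,3,5-trien-1-yl]-4,6,7-trimethyl-2-oxabicyclo[2.2.1]heptane-3,5-dione F3. F3 is used in place of 19 under the conditions of step 12 and gives tetraene 29.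

Step 12 (coupling and cascade). Fluoride may cause protodeboronation of 28 or damage the ketolactone, two hindered Z partners couple slowly, and the ratio of 31 to shimalactone A is not known in advance. The fallback sets out from 28 and 19 and returns at 29; it swaps the coupling polarity to a neutral Stille reaction. NaOH then I2 (THF, 0 °C, retention) converts 28 into (2E,4R,5E,7Z)-8-iodo-3,5,7-trimethylocta-2,5,7-trien-4-ol F4. Me6Sn2 with Pd(PPh3)4 converts 19 into (1S,4S,6R,7S)-7-[(1E,3E,5Z)-2,4-dimethyl-6-(trimethylstannyl)hepta-1,3,5-trien-1-yl]-4,6,7-trimethyl-2-oxabicyclo[2.2.1]heptane-3,5-dione F5. F4 and F5 are joined with Pd2(dba)3/AsPh3 in N-methylpyrrolidone at 23–40 °C to give tetraene 29, which closes to 31 as before. This does not change the diastereomer ratio, which is set by the substrate.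

**Further compounds**
F1 | step 5 | (1S,4S,6R,7S)-4,6,7-trimethyl-7-(2-methylprop-1-en-1-yl)-2-oxabicyclo[2.2.1]heptane-3,5-dione | CC(C)=C[C@]1(C)[C@H]2OC(=O)[C@]1(C)C(=O)[C@@H]2C
F2 | step 7 | (1S,4S,6R,7S)-7-[(1E,3E)-6,6-dibromo-2,4-dimethylhexa-1,3,5-trien-1-yl]-4,6,7-trimethyl-2-oxabicyclo[2.2.1]heptane-3,5-dione | BrC(Br)=C/C(C)=C/C(C)=C/[C@]1(C)[C@H]2OC(=O)[C@]1(C)C(=O)[C@@H]2C
F3 | step 7 | (1S,4S,6R,7S)-7-[(1E,3E,5Z)-6-bromo-2,4-dimethylhepta-1,3,5-trien-1-yl]-4,6,7-trimethyl-2-oxabicyclo[2.2.1]heptane-3,5-dione | C/C(Br)=C/C(C)=C/C(C)=C/[C@]1(C)[C@H]2OC(=O)[C@]1(C)C(=O)[C@@H]2C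
F4 | step 12 | (2E,4R,5E,7Z)-8-iodo-3,5,7-trimethylocta-2,5,7-trien-4-ol | C/C=C(\C)[C@@H](O)/C(C)=C/C(C)=C\I
F5 | step 12 | (1S,4S,6R,7S)-7-[(1E,3E,5Z)-2,4-dimethyl-6-(trimethylstannyl)hepta-1,3,5-trien-1-yl]-4,6,7-trimethyl-2-oxabicyclo[2.2.1]heptane-3,5-dione | C/C([Sn](C)(C)C)=C/C(C)=C/C(C)=C/[C@]1(C)[C@H]2OC(=O)[C@]1(C)C(=O)[C@@H]2C
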